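(All runs are simulated with made-up constants, and the scatter is random.)

Amounts come first. In the red run at 4.00 min, G is down to 27.0% of its charge and E stands at 10.4%, so 62.6% of the G charged sits in an unseen intermediate. In the violet run E levels near 34.8%, and the L charge there is 35.0% of G, so each E takes one L.

| setting | red | ochre | violet | zeta | epsilon | alpha | delta |
|---|---|---|---|---|---|---|---|
| G | 0.10 M | 0.10 M | 0.20 M | 0.10 M | 0.10 M | 0.10 M | 0.10 M |
| L | 0.035 M | 0.053 M | 0.070 M | 0.0700 M | 0.0700 M | 0.0700 M | 0.0700 M |
| X | 2.5 mM | 2.5 mM | 2.5 mM | 2.5 mM | 2.5 mM | 2.5 mM | 2.5 mM |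
| temperature | 95 °C | 128 °C | 95 °C | 140 °C |  | 110 °C | 80 °C |
| remark | run made earlier | run made earlier | run made earlier |  | at 140 °C until 2.0 min, from then on at 80 °C |  |  |
| time |  |  |  | 2.5 min | 2.5 min | 2.5 min | 2.5 min |

| run | time / min | E / % | G / % |
|---|---|---|---|
| red | 1.50 | 2.9 | 61.3 |
| red | 2.50 | 5.1 | 44.7 |
| red | 4.00 | 10.4 | 27.0 |
| red | 8.00 | 21.7 | 8.4 |
| red | 15.0 | 31.4 | 0.2 |
| ochre | 0.667 | 10.6 | 54.0 |
| ochre | 1.33 | 20.9 | 29.5 |
| ochre | 1.50 | 26.0 | 24.7 |
| ochre | 2.50 | 35.8 | 9.2 |
| violet | 1.50 | 3.7 | 61.6 |
| violet | 4.00 | 18.3 | 27.9 |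
| violet | 6.00 | 23.9 | 14.9 |
| violet | 10.0 | 31.7 | 2.1 |
| violet | 15.0 | 34.8 | 0.4 |

(standard deviation of a reading: 1 percentage point)

- a reading or a percentage of E counts all its forms, free or not

- the flask with the highest amount of E, in percent of the G charged ("all alike" if they lie within 1.5 percentage points) (zeta / epsilon / alpha / delta / all alike)
- final E, as a percentage of the G charged, in zeta
- final E, as a percentage of the G charged, in epsilon
- final E, as a percentage of the G charged, in alpha
- final E, as a percentage of the G charged, in delta

G therefore passes two steps in a row. The G readings give the first pace as 0.327 min⁻¹ at 95 °C and 0.954 min⁻¹ at 128 °C. The second step is pseudo-first-order in the intermediate at a given [L]. E gained per minute over the intermediate present, scaled to [L] = 0.0700 M, reads 0.158 min⁻¹ and 0.714 min⁻¹ at those temperatures.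

Each logarithm of a pace is taken as straight in temperature. A reciprocal pace is a wait, and waits in a row add. For zeta the summed wait is 1.52 min, for alpha 5.07 min, and for delta 17.6 min.

Time divided by this wait gives one number, Φ, the count of waits served. In epsilon the hot and cool minutes are counted apart and added, so Φ = 1.35. Zeta has 1.65, alpha 0.493 and delta 0.142, which spans 1.07 powers of ten. Taking the two steps as equal and [L] as held at its charge, this reckoning puts the share of the G charged turned to E at 1 − (1 + 2Φ)·exp(−2Φ).

Was one number enough? For the red run at 2.50 min, a reading not used for its paces, the curve gives 4.09% against a reading of 5.1%, with a scatter of 1 percentage point. For the ochre run at 2.50 min it gives 51.5%, close to the L charge of 53.0%, against a reading of 35.8%. So one number is not enough near the charge of L, the limiting reagent: there the ochre reading stands at 0.695 of the curve, a ratio read from a single reading, which this reckoning carries over as a factor.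

This reckoning therefore gives delta 3.35% and alpha 25.9%, both straight off the curve, with the factor applied to zeta, 58.5%, and epsilon, 52.1%.

The forecast, holding that “G decay is clean first order”, names zeta as highest and gives zeta 55%, epsilon 50%, alpha 23% and delta 3.5%, with zeta and alpha lower than here.

The flasks give zeta 57.7%, ahead of the rest, then epsilon 52.6%, alpha 24.4% and delta 3.37%.

    G + X → X + J (k = 3.56 L mol⁻¹ s⁻¹, Ea = 40.0 kJ mol⁻¹)
    L + X + J → X + E (k = 33.2 L² mol⁻² s⁻¹, Ea = 58.0 kJ mol⁻¹)
    D ⇌ E, rate k3*(cs3 - [E]) while solid is left; crystals form when [E] > cs3 (solubility = 1.20 mM, k = 0.0809 s⁻¹)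
    (constants at 110 °C)

At the end of zeta, D holds 54.3% of the G charged and is counted in E, and the limit of solubility of E does not move the figure. Both steps carry X, so each pace follows [X], and Φ follows it too. The neighbour of epsilon charged with 6.3 × 10⁻⁴ M of X has Φ = 0.339, and the curve gives 14.8%. That flask stands at 13.4%.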